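**Retrosynthetic overview**
- Erycibenin B ⇐ its 5,7-di-O-benzyl ether; hydrogenolysis is the last step.
- Ring C (the pyranone, the only ring that is built) ⇐ ortho-(methoxymethoxy)aryl benzyl ketone + one carbon. Acid frees only the MOM-bearing oxygen, which closes O1–C2 and so places the side chain at C8.
- Aryl ketone ⇐ aryllithium (second ortho-metalation beside the same OMOM group) + Weinreb amide of 4-hydroxyphenylacetic acid (ring B, bought).
- Key disconnection, C8–CH2: mirror-symmetric 1,3-bis(benzyloxy)-5-(methoxymethoxy)benzene (ring A, bought as the phenol) + methyl (S)-glycidate + 2 MeMgBr in one flask. The (S) centre is taken over unchanged from the glycidate.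
- Ring order: rings A and B are purchased arenes; ring C is closed in the second-last step.

Assumption: the [C@@H] centre of the target is (S) by CIP analysis; 3,5-bis(benzyloxy)phenol, methyl (S)-glycidate, 4-hydroxyphenylacetic acid and all reagents are bought.

**Step 1**
Reactants: 1 3,5-bis(benzyloxy)phenol
Product: 2 1,3-bis(benzyloxy)-5-(methoxymethoxy)benzene
Conditions: MOMCl (1.3 equiv), K2CO3, acetone, 0 °C → rt
Reagents that add atoms: chloromethyl methyl ether, COCCl
Why: Base-mediated O-alkylation of the only free phenol (Williamson-type acetal protection) puts the one strongly chelating directing group on the oxygen that later becomes O1 of ring C.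

**Step 2**
Reactants: 2 1,3-bis(benzyloxy)-5-(methoxymethoxy)benzene; 3 methyl (2S)-oxirane-2-carboxylate
Product: 7 (2S)-1-[2,4-bis(benzyloxy)-6-(methoxymethoxy)phenyl]-3-methylbutane-2,3-diol, via aryllithium 4 (not isolated), via arylmagnesium bromide 5 (not isolated), via bromomagnesium alkoxide ester 6 (not isolated)
Conditions: n-BuLi (1.1 equiv), THF, 0 °C; MgBr2 (1.2 equiv), 0 °C; cannulate into 3 (1.2 equiv), CuI (10 mol%), THF, −40 → −20 °C; then MeMgBr (4 equiv), −20 → 0 °C
Reagents that add atoms: methylmagnesium bromide, C[Mg]Br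
Why: Directed ortho-metalation beside the OMOM group (two equivalent sites, favoured over the single site between the weakly directing benzyloxy groups) removes the mirror symmetry of 2, the copper-catalysed Grignard opening of the glycidic ester is an SN2 attack at the unsubstituted C3 so the (S) centre of 3 is carried over untouched, and double Grignard addition of MeMgBr to the ester of 6 completes the diol in the same flask.

**Step 3**
Reactants: 8 (4-hydroxyphenyl)acetic acid
Product: 10 2-(4-hydroxyphenyl)-N-methoxy-N-methylacetamide, via acyl imidazolide 9 (not isolated)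
Conditions: 1,1'-carbonyldiimidazole (CDI, 1.05 equiv), THF, rt; then MeNHOMe·HCl (1.2 equiv), rt
Reagents that add atoms: N,O-dimethylhydroxylamine hydrochloride, CNOC.Cl
Why: Weinreb amide synthesis through the acyl imidazolide works because CDI activates the carboxylic acid much faster than the phenol and N,O-dimethylhydroxylamine then displaces imidazole.

**Step 4**
Reactants: 7 (2S)-1-[2,4-bis(benzyloxy)-6-(methoxymethoxy)phenyl]-3-methylbutane-2,3-diol; 10 2-(4-hydroxyphenyl)-N-methoxy-N-methylacetamide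
Product: 13 1-{4,6-bis(benzyloxy)-3-[(2S)-2,3-dihydroxy-3-methylbutyl]-2-(methoxymethoxy)phenyl}-2-(4-hydroxyphenyl)ethan-1-one, via trilithiated diol 11 (not isolated), via lithium phenolate 12 (not isolated)
Conditions: 7, n-BuLi (3.3 equiv), THF, −78 → 0 °C; then 12 (1.3 equiv; from 10, LiN(SiMe3)2 (1.0 equiv), THF, −78 °C), −78 → 0 °C
Reagents that add atoms: none
Why: A second directed ortho-metalation, steered by the OMOM group towards its only free neighbouring position, is followed by Weinreb ketone synthesis, in which the chelated tetrahedral adduct stops at the ketone and the para-phenolate of 12 lowers the acidity of its benzylic CH2 so that addition outruns enolisation; the stereocentre is remote and sits as a lithium alkoxide.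

**Step 5**
Reactants: 13 1-{4,6-bis(benzyloxy)-3-[(2S)-2,3-dihydroxy-3-methylbutyl]-2-(methoxymethoxy)phenyl}-2-(4-hydroxyphenyl)ethan-1-one
Product: 15 5,7-bis(benzyloxy)-8-[(2S)-2,3-dihydroxy-3-methylbutyl]-3-(4-hydroxyphenyl)-4H-chromen-4-one, via enaminone 14 (not isolated)
Conditions: t-BuOCH(NMe2)2 (4 equiv), THF, 65 °C; evaporate; then 2 M HCl, MeOH, 45 °C
Reagents that add atoms: tert-butoxybis(dimethylamino)methane, CC(C)(C)OC(N(C)C)N(C)C
Why: Aminomethylenation of the active methylene by Bredereck's reagent gives enaminone 14, and acid then cleaves only the MOM acetal so that the single free ortho phenol, the one next to the side chain, closes ring C by addition–elimination with loss of dimethylamine (enaminone route to isoflavones), which fixes the side chain at C8 and leaves the stereocentre untouched.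

**Step 6**
Reactants: 15 5,7-bis(benzyloxy)-8-[(2S)-2,3-dihydroxy-3-methylbutyl]-3-(4-hydroxyphenyl)-4H-chromen-4-one
Product: 16 erycibenin B, 5,7-dihydroxy-8-[(2S)-2,3-dihydroxy-3-methylbutyl]-3-(4-hydroxyphenyl)-4H-chromen-4-one
Conditions: H2 (1 atm), Pd/C (10 wt%), EtOAc/MeOH, rt
Reagents that add atoms: none
Why: Catalytic hydrogenolysis of the two aryl benzyl ethers is much faster than reduction of the chromone C2=C3 bond at 1 atm, and the homobenzylic diol is inert to it, so the (S) centre survives.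

**Compound list**
1 | 3,5-bis(benzyloxy)phenol | Oc1cc(OCc2ccccc2)cc(OCc2ccccc2)c1 | starting material
2 | 1,3-bis(benzyloxy)-5-(methoxymethoxy)benzene | COCOc1cc(OCc2ccccc2)cc(OCc2ccccc2)c1 | intermediate
3 | methyl (2S)-oxirane-2-carboxylate (methyl (S)-glycidate) | COC(=O)[C@@H]1CO1 | starting material
4 | [2,4-bis(benzyloxy)-6-(methoxymethoxy)phenyl]lithium | [Li]c1c(OCOC)cc(OCc2ccccc2)cc1OCc1ccccc1 | intermediate
5 | [2,4-bis(benzyloxy)-6-(methoxymethoxy)phenyl]magnesium bromide | Br[Mg]c1c(OCOC)cc(OCc2ccccc2)cc1OCc1ccccc1 | intermediate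
6 | methyl (2S)-3-[2,4-bis(benzyloxy)-6-(methoxymethoxy)phenyl]-2-[(bromomagnesio)oxy]propanoate | COC(=O)[C@@H](O[Mg]Br)Cc1c(OCOC)cc(OCc2ccccc2)cc1OCc1ccccc1 | intermediate
7 | (2S)-1-[2,4-bis(benzyloxy)-6-(methoxymethoxy)phenyl]-3-methylbutane-2,3-diol | CC(C)(O)[C@@H](O)Cc1c(OCOC)cc(OCc2ccccc2)cc1OCc1ccccc1 | intermediate
8 | (4-hydroxyphenyl)acetic acid | OC(=O)Cc1ccc(O)cc1 | starting material
9 | 1-[(4-hydroxyphenyl)acetyl]-1H-imidazole | O=C(Cc1ccc(O)cc1)n1ccnc1 | intermediate
10 | 2-(4-hydroxyphenyl)-N-methoxy-N-methylacetamide | CON(C)C(=O)Cc1ccc(O)cc1 | intermediate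
11 | {2,4-bis(benzyloxy)-5-[(2S)-2,3-bis(lithiooxy)-3-methylbutyl]-6-(methoxymethoxy)phenyl}lithium | CC(C)(O[Li])[C@@H](O[Li])Cc1c(OCOC)c([Li])c(OCc2ccccc2)cc1OCc1ccccc1 | intermediate
12 | lithium 4-{2-[methoxy(methyl)amino]-2-oxoethyl}phenolate | CON(C)C(=O)Cc1ccc(O[Li])cc1 | intermediate
13 | 1-{4,6-bis(benzyloxy)-3-[(2S)-2,3-dihydroxy-3-methylbutyl]-2-(methoxymethoxy)phenyl}-2-(4-hydroxyphenyl)ethan-1-one | CC(C)(O)[C@@H](O)Cc1c(OCOC)c(C(=O)Cc2ccc(O)cc2)c(OCc2ccccc2)cc1OCc1ccccc1 | intermediate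
14 | 1-{4,6-bis(benzyloxy)-3-[(2S)-2,3-dihydroxy-3-methylbutyl]-2-(methoxymethoxy)phenyl}-3-(dimethylamino)-2-(4-hydroxyphenyl)prop-2-en-1-one (alkene geometry not defined) | CC(C)(O)[C@@H](O)Cc1c(OCOC)c(C(=O)C(=CN(C)C)c2ccc(O)cc2)c(OCc2ccccc2)cc1OCc1ccccc1 | intermediate
15 | 5,7-bis(benzyloxy)-8-[(2S)-2,3-dihydroxy-3-methylbutyl]-3-(4-hydroxyphenyl)-4H-chromen-4-one | CC(C)(O)[C@@H](O)Cc1c(OCc2ccccc2)cc(OCc2ccccc2)c2c(=O)c(-c3ccc(O)cc3)coc12 | intermediate
16 | erycibenin B, 5,7-dihydroxy-8-[(2S)-2,3-dihydroxy-3-methylbutyl]-3-(4-hydroxyphenyl)-4H-chromen-4-one | CC(C)(O)[C@@H](O)Cc1c(O)cc(O)c2c(=O)c(-c3ccc(O)cc3)coc12 | target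

**Totals**
Total step count: 6. Longest linear sequence: 5 (steps 1, 2, 4, 5, 6; step 3 makes the side fragment 10).

**Steps most likely to fail**

Step 2 is the most exposed. The metalation must choose the position between OMOM and OBn over the one between the two OBn groups. A doubly ortho-substituted aryl copper/magnesium species must open the glycidate at C3 without attacking the ester. Three organometallic events are telescoped. The fallback sets out from 2 and 3 and returns at 7. It forms the aryl–CH2 bond on a finished carbinol epoxide, without copper and without an ester in the flask. Compound 3 is treated with MeMgBr (Et2O, −78 °C) to give 2-[(2S)-oxiran-2-yl]propan-2-ol F1. Silylation (Et3SiOTf, 2,6-lutidine, CH2Cl2, −78 °C) gives triethyl({2-[(2S)-oxiran-2-yl]propan-2-yl}oxy)silane F2. Aryllithium 4, made from 2 as in step 2, opens F2 at the terminal carbon in the presence of BF3·OEt2 (THF, −78 °C) to give (2S)-1-[2,4-bis(benzyloxy)-6-(methoxymethoxy)phenyl]-3-methyl-3-[(triethylsilyl)oxy]butan-2-ol F3. Bu4NF (THF, rt) then gives 7.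

Step 4 asks a trilithiated, doubly ortho-substituted aryllithium to add to an enolisable, phenolate-bearing amide. Incomplete metalation, enolisation of 12 or poor solubility can each cut the yield. The fallback sets out from 7 and returns at 15. It builds ring C before ring B is attached and so needs no arylacetyl electrophile. Species 11, made from 7 as in step 4, is quenched with N-methoxy-N-methylacetamide to give 1-{4,6-bis(benzyloxy)-3-[(2S)-2,3-dihydroxy-3-methylbutyl]-2-(methoxymethoxy)phenyl}ethan-1-one F4. HCl in MeOH removes the MOM group to give 1-{4,6-bis(benzyloxy)-3-[(2S)-2,3-dihydroxy-3-methylbutyl]-2-hydroxyphenyl}ethan-1-one F5. Me2NCH(OMe)2 (THF, 60 °C) gives (2E)-1-{4,6-bis(benzyloxy)-3-[(2S)-2,3-dihydroxy-3-methylbutyl]-2-hydroxyphenyl}-3-(dimethylamino)prop-2-en-1-one F6. I2 (CHCl3, rt) closes and iodinates it to 5,7-bis(benzyloxy)-8-[(2S)-2,3-dihydroxy-3-methylbutyl]-3-iodo-4H-chromen-4-one F7. Suzuki–Miyaura coupling of F7 with 4-hydroxyphenylboronic acid (Pd(PPh3)4, Na2CO3, DME/H2O, 80 °C) gives 15.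

Step 5 may stall at the aminomethylenation. The ketone of 13 is twisted out of plane by two ortho substituents, and its free OH groups consume the formamide acetal. The fallback sets out from 13 and returns at 15, and it reverses the order of events. HCl in MeOH (40 °C) first removes the MOM group to give the chelated, planar ortho-hydroxy ketone 1-{4,6-bis(benzyloxy)-3-[(2S)-2,3-dihydroxy-3-methylbutyl]-2-hydroxyphenyl}-2-(4-hydroxyphenyl)ethan-1-one F8. The ring carbon is then inserted as an orthoester (HC(OEt)3, morpholine, DMF, 100 °C; dilute acid work-up frees the diol) to give 15.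

**Further compounds**
F1 | step 2 | 2-[(2S)-oxiran-2-yl]propan-2-ol | CC(C)(O)[C@@H]1CO1
F2 | step 2 | triethyl({2-[(2S)-oxiran-2-yl]propan-2-yl}oxy)silane | CC[Si](CC)(CC)OC(C)(C)[C@@H]1CO1
F3 | step 2 | (2S)-1-[2,4-bis(benzyloxy)-6-(methoxymethoxy)phenyl]-3-methyl-3-[(triethylsilyl)oxy]butan-2-ol | CC[Si](CC)(CC)OC(C)(C)[C@@H](O)Cc1c(OCOC)cc(OCc2ccccc2)cc1OCc1ccccc1
F4 | step 4 | 1-{4,6-bis(benzyloxy)-3-[(2S)-2,3-dihydroxy-3-methylbutyl]-2-(methoxymethoxy)phenyl}ethan-1-one | CC(C)(O)[C@@H](O)Cc1c(OCOC)c(C(C)=O)c(OCc2ccccc2)cc1OCc1ccccc1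
F5 | step 4 | 1-{4,6-bis(benzyloxy)-3-[(2S)-2,3-dihydroxy-3-methylbutyl]-2-hydroxyphenyl}ethan-1-one | CC(C)(O)[C@@H](O)Cc1c(O)c(C(C)=O)c(OCc2ccccc2)cc1OCc1ccccc1
F6 | step 4 | (2E)-1-{4,6-bis(benzyloxy)-3-[(2S)-2,3-dihydroxy-3-methylbutyl]-2-hydroxyphenyl}-3-(dimethylamino)prop-2-en-1-one | CC(C)(O)[C@@H](O)Cc1c(O)c(C(=O)/C=C/N(C)C)c(OCc2ccccc2)cc1OCc1ccccc1
F7 | step 4 | 5,7-bis(benzyloxy)-8-[(2S)-2,3-dihydroxy-3-methylbutyl]-3-iodo-4H-chromen-4-one | CC(C)(O)[C@@H](O)Cc1c(OCc2ccccc2)cc(OCc2ccccc2)c2c(=O)c(I)coc12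
F8 | step 5 | 1-{4,6-bis(benzyloxy)-3-[(2S)-2,3-dihydroxy-3-methylbutyl]-2-hydroxyphenyl}-2-(4-hydroxyphenyl)ethan-1-one | CC(C)(O)[C@@H](O)Cc1c(O)c(C(=O)Cc2ccc(O)cc2)c(OCc2ccccc2)cc1OCc1ccccc1
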